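**Unit and runs.** Percent of the G charged was my unit, and in it I read the larch run, the flask asked about, followed so far to 60.0 min.

- larch: G 0.71 M; the very flask that is asked about, followed so far
- flask: G 0.71 M; time 2.5 h

larch run (percent of the G charged)

| time / min | G / % | J / % | D / % | E / % |
|---|---|---|---|---|
| 8.00 | 47 | 6 | 41 | 5 |
| 20.0 | 28 | 15 | 46 | 11 |
| 40.0 | 21 | 18 | 40 | 21 |
| 60.0 | 15 | 23 | 32 | 32 |

(scatter of a reading: 1.5 percentage points)

- a reading or a percentage of J counts all its forms, free or not

* the species that holds most of what was charged as G, at 2.5 h (G / J / D / E)
* the largest share itself, whichever of these holds it, in percent of the G charged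

**Drain share.** The G/D readings stood at 0.525 and 0.469, which I took for a pre-equilibrium, so I lumped G and D into one pool. Over those readings E gained 11 percentage points and J 5 points. That gave 0.688 as the drain share, the selectivity with which what leaves the pool arrives as E.

**Two extremes.** My first extreme froze the pool at its last reading, 47.0%, which kept E at 32%, level with the D reading. My second drained the pool fully, which put E at 64.3%.

**Between them.** The pool had fallen from a reading of 61.0%, which I read as a first-order constant of 0.0130 /min, so I expected 14.5% left at 2.5 h. My reckoning put E at 54.3%, more than J at 33.1%.

**The forecast.** It named E at 55%, above my figure: “E therefore holds the most, barring reversibility or inhibition”.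

**The flask.** It gave E at 55.9%, with the pool at 14.8% and the drain share since the last reading at 0.741.

    G → J (k = 0.0141 /min)
    G ⇌ D (K = 2.05, k = 0.0960 /min)
    X ⇌ J, rate k3*(cs3 - [J]) while solid is left; crystals form when [J] > cs3 (solubility = 0.180 M, k = 0.477 /min)
    D → E (k = 0.0120 /min)
    J ⇌ E (K = 2.60, k = 0.00613 /min)

**Longer flask.** The neighbouring flask, left until 10 h, took the same reckoning. The constant gave a pool of 0.0412%, and that flask held G 0.0159% and D 0.0332%. The drain share gave E 64.3%, and that flask held 66.4%, a share of 0.733. J stood at 33.5%, of which the crystals X held 8.15%.

The numbers in the tables come from a simulation from invented constants; the scatter is artificial.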